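The route rests on disconnecting the O1–C8a bond of the pyranone (ring C). In ring A of the target, O1 on C8a and the hydroxyls on C5 and C7 sit ortho, ortho and para to C4a, the carbon that carries the C4 carbonyl. These are the sites at which a ketone activates fluoride displacement on a 2,4,6-trifluorophenyl ring. The precursor is therefore an α-hydroxymethylene 2,4,6-trifluorophenyl ketone that already carries the complete O-benzylated chroman unit on the enol carbon. In one operation its enolate oxygen displaces an ortho fluoride, forming O1–C8a and ring C as a 5,7-difluoroisoflavone. The remaining fluorides are then exchanged for benzyloxy groups and all benzyl ethers are removed together.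

Key step: step 6

Assumption: 12 is drawn as its chelated Z-enol (in equilibrium with the α-formyl ketone tautomer), enaminone 11 is drawn E although its geometry is lost on hydrolysis, and the mono-ether 14 is taken as the C7-substituted isomer.

Step 1
Reactants: 1 5-bromo-2-hydroxy-3-methoxybenzaldehyde
Product: 2 4-bromo-2-(hydroxymethyl)-6-methoxyphenol
Conditions: NaBH4, MeOH, 0 °C to rt
Reagents that add atoms: none
Why: Chemoselective borohydride reduction of the aromatic aldehyde to the salicyl alcohol; the phenol, aryl bromide and methyl ether are inert to NaBH4.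

Step 2
Reactants: 2 4-bromo-2-(hydroxymethyl)-6-methoxyphenol; 3 2-methylpropene
Product: 5 6-bromo-8-methoxy-2,2-dimethylchroman, via o-quinone methide 4 (not isolated)
Conditions: 2-methylpropene (excess), toluene, sealed autoclave, 170 °C
Reagents that add atoms: none
Why: Thermal dehydration of the salicyl alcohol gives the o-quinone methide 4, which is trapped by the 1,1-disubstituted alkene in an inverse-electron-demand hetero-Diels–Alder reaction; the alkene CH2 bonds to the electrophilic methide carbon and oxygen to the tertiary carbon, so only the 2,2-dimethyl regioisomer is expected and no stereocenter arises.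

Step 3
Reactants: 5 6-bromo-8-methoxy-2,2-dimethylchroman
Product: 7 8-(benzyloxy)-6-bromo-2,2-dimethylchroman, via sodium chromanolate 6 (not isolated)
Conditions: NaSEt, DMF, 120 °C; then BnBr (excess), rt
Reagents that add atoms: benzyl bromide, BrCc1ccccc1
Why: Nucleophilic (SN2) demethylation by ethanethiolate attacks only the unhindered methyl group and leaves the tertiary alkyl aryl ether of the chroman and the aryl bromide intact, and the phenoxide 6 is benzylated in the same flask by Williamson ether synthesis while surplus thiolate is consumed by the excess benzyl bromide.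

Step 4
Reactants: 7 8-(benzyloxy)-6-bromo-2,2-dimethylchroman; 8 2',4',6'-trifluoroacetophenone (1.3 equiv)
Product: 9 2-[8-(benzyloxy)-2,2-dimethylchroman-6-yl]-1-(2,4,6-trifluorophenyl)ethan-1-one
Conditions: Pd2(dba)3 (cat.), Xantphos, K3PO4, toluene, 90 °C
Reagents that add atoms: none
Why: Palladium-catalysed ketone α-arylation (Buchwald–Hartwig type) by oxidative addition of the aryl bromide to zerovalent palladium, exchange for the potassium enolate of the methyl ketone and C–C reductive elimination; the weak, non-nucleophilic phosphate base spares the activated C–F bonds, and the wide-bite-angle ligand with excess ketone favours monoarylation.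

Step 5
Reactants: 9 2-[8-(benzyloxy)-2,2-dimethylchroman-6-yl]-1-(2,4,6-trifluorophenyl)ethan-1-one; 10 N,N-dimethylformamide dimethyl acetal
Product: 12 (Z)-2-[8-(benzyloxy)-2,2-dimethylchroman-6-yl]-3-hydroxy-1-(2,4,6-trifluorophenyl)prop-2-en-1-one, via enaminone 11 (not isolated)
Conditions: Me2NCH(OMe)2, toluene, 80 °C; concentrate; then 1 M HCl (aq), THF, rt
Reagents that add atoms: water, O
Why: Condensation of the doubly activated benzylic methylene with the formamide acetal gives enaminone 11, and mild acid hydrolysis of this vinylogous amide unmasks the β-keto aldehyde as its chelated Z-enol while holding dimethylamine as its salt so that it cannot attack the fluoroarene.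

Step 6
Reactants: 12 (Z)-2-[8-(benzyloxy)-2,2-dimethylchroman-6-yl]-3-hydroxy-1-(2,4,6-trifluorophenyl)prop-2-en-1-one
Product: 13 3-[8-(benzyloxy)-2,2-dimethylchroman-6-yl]-5,7-difluoro-4H-chromen-4-one
Conditions: K2CO3 (1.5 equiv), dry DMF, 60 °C
Reagents that add atoms: none
Why: K2CO3 deprotonates the acidic enol, the enolate oxygen adds to a fluorine-bearing carbon ortho to the ketone to give a Meisenheimer adduct whose charge is delocalised into the carbonyl and stabilised inductively by the two other fluorines, and fluoride is then expelled (addition–elimination SNAr). The closest known reaction type is the base-mediated intramolecular SNAr cyclisation of 2-fluorophenyl β-keto enols and enaminones to chromones and 4-quinolones. Ring C is closed by a six-membered, exo-type attack of the oxygen on the sp2 carbon that becomes C8a, which forms the O1–C8a bond. No stereocenter is formed. The step needs O- rather than C-attack of the ambident enolate and a single site of substitution: the first is enforced because only oxygen reaches an ortho carbon through a six-membered transition state, the second because the two ortho carbons of the symmetric 2,4,6-trifluorophenyl ring are equivalent. Enol geometry is not limiting, since the enolate isomerises freely, and moderate dilution lets the ring closure outrun intermolecular attack at the para fluoride.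

Step 7
Reactants: 13 3-[8-(benzyloxy)-2,2-dimethylchroman-6-yl]-5,7-difluoro-4H-chromen-4-one
Product: 15 5,7-bis(benzyloxy)-3-[8-(benzyloxy)-2,2-dimethylchroman-6-yl]-4H-chromen-4-one, via monobenzyl ether 14 (not isolated)
Conditions: BnOH (2.3 equiv), NaH (2.2 equiv), THF, 0 °C; then 13, DMF, 0 °C to rt
Reagents that add atoms: benzyl alcohol (as its sodium alkoxide), OCc1ccccc1
Why: Two successive intermolecular SNAr displacements at C7 (para to C4a) and C5 (ortho to C4a), both activated by the C4 carbonyl; the first benzyloxy group lies meta to the second reaction site and so should not retard it, and only a slight excess of alkoxide at low temperature is used so that reversible addition at C2 does not lead to opening of the pyranone.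

Step 8
Reactants: 15 5,7-bis(benzyloxy)-3-[8-(benzyloxy)-2,2-dimethylchroman-6-yl]-4H-chromen-4-one
Product: 16 5,7-dihydroxy-3-(8-hydroxy-2,2-dimethylchroman-6-yl)-4H-chromen-4-one
Conditions: H2 (1 atm), Pd/C (10 wt% palladium on carbon), EtOAc–MeOH, rt
Reagents that add atoms: none
Why: Catalytic hydrogenolysis of the three benzyl aryl ethers, stopped after uptake of three equivalents of hydrogen so that the chromone C2=C3 bond and the chroman ether remain untouched.

Compound list
1 | 5-bromo-2-hydroxy-3-methoxybenzaldehyde | COc1cc(Br)cc(C=O)c1O | starting material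
2 | 4-bromo-2-(hydroxymethyl)-6-methoxyphenol | COc1cc(Br)cc(CO)c1O | intermediate
3 | 2-methylpropene | C=C(C)C | starting material
4 | 4-bromo-2-methoxy-6-methylidenecyclohexa-2,4-dien-1-one (o-quinone methide) | COC1=CC(Br)=CC(=C)C1=O | intermediate
5 | 6-bromo-8-methoxy-2,2-dimethylchroman | COc1cc(Br)cc2CCC(C)(C)Oc12 | intermediate
6 | sodium 6-bromo-2,2-dimethylchroman-8-olate | [Na+].[O-]c1cc(Br)cc2CCC(C)(C)Oc12 | intermediate
7 | 8-(benzyloxy)-6-bromo-2,2-dimethylchroman | CC1(C)CCc2cc(Br)cc(OCc3ccccc3)c2O1 | intermediate
8 | 2',4',6'-trifluoroacetophenone | CC(=O)c1c(F)cc(F)cc1F | starting material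
9 | 2-[8-(benzyloxy)-2,2-dimethylchroman-6-yl]-1-(2,4,6-trifluorophenyl)ethan-1-one | O=C(Cc1cc(OCc2ccccc2)c2OC(C)(C)CCc2c1)c1c(F)cc(F)cc1F | intermediate
10 | N,N-dimethylformamide dimethyl acetal | COC(OC)N(C)C | starting material
11 | (E)-2-[8-(benzyloxy)-2,2-dimethylchroman-6-yl]-3-(dimethylamino)-1-(2,4,6-trifluorophenyl)prop-2-en-1-one | CN(C)/C=C(/C(=O)c1c(F)cc(F)cc1F)c1cc(OCc2ccccc2)c2OC(C)(C)CCc2c1 | intermediate
12 | (Z)-2-[8-(benzyloxy)-2,2-dimethylchroman-6-yl]-3-hydroxy-1-(2,4,6-trifluorophenyl)prop-2-en-1-one | O/C=C(\C(=O)c1c(F)cc(F)cc1F)c1cc(OCc2ccccc2)c2OC(C)(C)CCc2c1 | intermediate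
13 | 3-[8-(benzyloxy)-2,2-dimethylchroman-6-yl]-5,7-difluoro-4H-chromen-4-one | CC1(C)CCc2cc(-c3coc4cc(F)cc(F)c4c3=O)cc(OCc3ccccc3)c2O1 | intermediate
14 | 7-(benzyloxy)-3-[8-(benzyloxy)-2,2-dimethylchroman-6-yl]-5-fluoro-4H-chromen-4-one | CC1(C)CCc2cc(-c3coc4cc(OCc5ccccc5)cc(F)c4c3=O)cc(OCc3ccccc3)c2O1 | intermediate
15 | 5,7-bis(benzyloxy)-3-[8-(benzyloxy)-2,2-dimethylchroman-6-yl]-4H-chromen-4-one | CC1(C)CCc2cc(-c3coc4cc(OCc5ccccc5)cc(OCc5ccccc5)c4c3=O)cc(OCc3ccccc3)c2O1 | intermediate
16 | 5,7-dihydroxy-3-(8-hydroxy-2,2-dimethylchroman-6-yl)-4H-chromen-4-one | CC1(C)CCc2cc(-c3coc4cc(O)cc(O)c4c3=O)cc(O)c2O1 | target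

Total step count: 8. Longest linear sequence: 8 steps (1 to 16); compounds 3, 8 and 10 are purchased.

Steps most likely to fail

Step 7. The second fluoride exchange may lag behind the first, and during that time benzyl oxide can add at C2 and open the pyranone with loss of the formyl carbon. The fallback sets out from 13 and comes back at 16. One equivalent of sodium benzyl oxide in DMF at −20 °C should stop at the mono-ether 14, which is isolated. The last fluoride is then replaced by hydroxyl under weakly basic conditions with (E)-benzaldoxime and Cs2CO3 in DMSO at 70 °C. The oximate displaces fluoride to give 5-{[(E)-benzylideneamino]oxy}-7-(benzyloxy)-3-[8-(benzyloxy)-2,2-dimethylchroman-6-yl]-4H-chromen-4-one F1, which is not isolated. It fragments under the same base to benzonitrile and 7-(benzyloxy)-3-[8-(benzyloxy)-2,2-dimethylchroman-6-yl]-5-hydroxy-4H-chromen-4-one F2. Hydrogenolysis of the two benzyl ethers of F2 under the conditions of step 8 gives 16.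

Step 2. Self-condensation and oligomerisation of the o-quinone methide may outrun its cycloaddition with a gaseous, only moderately nucleophilic alkene. The fallback builds the ring by ionic steps; it sets out from 1 and comes back at 5. Claisen–Schmidt condensation of 1 with excess acetone (NaOH, water, rt) should give (E)-4-(5-bromo-2-hydroxy-3-methoxyphenyl)but-3-en-2-one F3. Excess MeMgBr in THF at 0 °C adds 1,2 to give 4-bromo-2-[(E)-3-hydroxy-3-methylbut-1-en-1-yl]-6-methoxyphenol F4. Catalytic TsOH in warm toluene ionises the tertiary allylic alcohol and closes it to 6-bromo-8-methoxy-2,2-dimethyl-2H-chromene F5. Diimide (TsNHNH2, NaOAc, aqueous THF, reflux) then saturates C3=C4 without touching the C–Br bond and gives 5.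

Step 4. Base-mediated side reactions may compete with the coupling: fluoride displacement on the trifluorophenyl ring, self-condensation of the ketone, or a second arylation of the more acidic product. The fallback is a base-free arylation of a preformed enolate equivalent; it sets out from 8 (with 7) and comes back at 9. Ketone 8 is converted with Me3SiOTf and Et3N in CH2Cl2 at 0 °C into trimethyl{[1-(2,4,6-trifluorophenyl)ethenyl]oxy}silane F6. Heating F6 with bromide 7, Bu3SnF and catalytic PdCl2[P(o-tol)3]2 in toluene generates tributyl{[1-(2,4,6-trifluorophenyl)ethenyl]oxy}stannane F7 in the flask, and its palladium-catalysed arylation gives 9.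

Further compounds
F1 | step 7 | 5-{[(E)-benzylideneamino]oxy}-7-(benzyloxy)-3-[8-(benzyloxy)-2,2-dimethylchroman-6-yl]-4H-chromen-4-one | CC1(C)CCc2cc(-c3coc4cc(OCc5ccccc5)cc(O/N=C/c5ccccc5)c4c3=O)cc(OCc3ccccc3)c2O1
F2 | step 7 | 7-(benzyloxy)-3-[8-(benzyloxy)-2,2-dimethylchroman-6-yl]-5-hydroxy-4H-chromen-4-one | CC1(C)CCc2cc(-c3coc4cc(OCc5ccccc5)cc(O)c4c3=O)cc(OCc3ccccc3)c2O1
F3 | step 2 | (E)-4-(5-bromo-2-hydroxy-3-methoxyphenyl)but-3-en-2-one | COc1cc(Br)cc(/C=C/C(C)=O)c1O
F4 | step 2 | 4-bromo-2-[(E)-3-hydroxy-3-methylbut-1-en-1-yl]-6-methoxyphenol | COc1cc(Br)cc(/C=C/C(C)(C)O)c1O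
F5 | step 2 | 6-bromo-8-methoxy-2,2-dimethyl-2H-chromene | COc1cc(Br)cc2C=CC(C)(C)Oc12
F6 | step 4 | trimethyl{[1-(2,4,6-trifluorophenyl)ethenyl]oxy}silane | C=C(O[Si](C)(C)C)c1c(F)cc(F)cc1F
F7 | step 4 | tributyl{[1-(2,4,6-trifluorophenyl)ethenyl]oxy}stannane | C=C(O[Sn](CCCC)(CCCC)CCCC)c1c(F)cc(F)cc1F
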